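The target has no stereocentre, and its only C=C carries two identical methyl groups. It is therefore achiral and there is no enantiomer to select. 3-Hydroxy-2-methoxybenzaldehyde and diethyl (3,5-dimethoxybenzyl)phosphonate are taken as purchased catalogue compounds.

**Retrosynthetic overview**
- Target ⇒ prenylated bibenzyl mono-phenol + an acetoxy-transfer peroxide. A last-step ortho C–H acetoxylation makes the C4'–O bond and places the acetyl on the correct oxygen, so no catechol has to be differentiated.
- Prenylated bibenzyl phenol ⇒ bibenzyl phenol + prenyl bromide, by metalation between the two methoxy groups of ring A.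
- Bibenzyl phenol ⇒ stilbene ⇒ 3-hydroxy-2-methoxybenzaldehyde + 3,5-dimethoxybenzylphosphonate. The stilbene is hydrogenated before the prenyl alkene exists.
- Acetoxy-transfer peroxide ⇒ 3-chloroperoxybenzoic acid + acetic acid.
- No ring is formed. Rings A and B are bought intact and no protecting group is used.

**Step 1**
Reactants: 1 3-hydroxy-2-methoxybenzaldehyde; 2 diethyl (3,5-dimethoxybenzyl)phosphonate
Product: 3 3-[(E)-2-(3,5-dimethoxyphenyl)ethenyl]-2-methoxyphenol
Conditions: KOtBu (2.3 equiv), DMF, 0 °C to rt, 3 h; then 1 M HCl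
Reagents that add atoms: none
Why: Horner–Wadsworth–Emmons olefination; the phenoxide formed by the extra base is meta to the aldehyde and does not deactivate it, and the E/Z ratio does not matter because the alkene is reduced next.

**Step 2**
Reactants: 3 3-[(E)-2-(3,5-dimethoxyphenyl)ethenyl]-2-methoxyphenol
Product: 4 3-[2-(3,5-dimethoxyphenyl)ethyl]-2-methoxyphenol
Conditions: H2 (1 atm), 10% Pd/C, EtOAc/EtOH, rt
Reagents that add atoms: none
Why: Heterogeneous catalytic hydrogenation of a stilbene, run before the prenyl group is present so that no alkene selectivity is needed.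

**Step 3**
Reactants: 4 3-[2-(3,5-dimethoxyphenyl)ethyl]-2-methoxyphenol; 5 prenyl bromide (1-bromo-3-methylbut-2-ene)
Product: 7 3-{2-[3,5-dimethoxy-4-(3-methylbut-2-en-1-yl)phenyl]ethyl}-2-methoxyphenol, via dilithio species 6 (not isolated)
Conditions: n-BuLi (2.2 equiv), THF, 0 °C, 2 h; CuBr·SMe2 (10 mol%), 5 (1.2 equiv), −78 °C to 0 °C; aq NH4Cl
Reagents that add atoms: prenyl bromide, CC(C)=CCBr
Why: Directed ortho-metalation; the first equivalent of n-BuLi makes the lithium phenoxide, which leaves ring B with no C–H next to a good directing group, the second removes the C4–H between the two methoxy groups of ring A, and copper-catalysed SN2 allylation at the primary end of 5 gives the linear prenyl group, while the aggregated lithium phenoxide is too poor a nucleophile in cold THF to be O-alkylated.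

**Step 4**
Reactants: 8 3-chloroperoxybenzoic acid (buffer-washed and dried); 9 acetic acid
Product: 10 acetyl 3-chlorobenzoyl peroxide
Conditions: 9 (1.1 equiv), DCC (1.1 equiv), CH2Cl2, 0 °C, 2 h; filter, cold 5% aq Na2CO3 wash; kept as a titrated CH2Cl2 solution, never concentrated to dryness
Reagents that add atoms: acetic acid, CC(=O)O
Why: Carbodiimide coupling of a peracid with a carboxylic acid, the standard neutral route to unsymmetrical diacyl peroxides; the carbonate wash removes residual peracid that would otherwise epoxidise the prenyl group in step 5.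

**Step 5**
Reactants: 7 3-{2-[3,5-dimethoxy-4-(3-methylbut-2-en-1-yl)phenyl]ethyl}-2-methoxyphenol; 10 acetyl 3-chlorobenzoyl peroxide
Product: 13 4-{2-[3,5-dimethoxy-4-(3-methylbut-2-en-1-yl)phenyl]ethyl}-2-hydroxy-3-methoxyphenyl acetate (target), via aryl peracetate 11 (not isolated), via acetoxydienone 12 (not isolated)
Conditions: 10 (1.15 equiv), CH2Cl2 (0.2 M), argon, dark, 0 °C to 30 °C, 16–24 h; brief cold aq NaHCO3 wash, rapid chromatography on neutral silica
Reagents that add atoms: acetyl 3-chlorobenzoyl peroxide, CC(=O)OOC(=O)c1cccc(Cl)c1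
Why: Proposed new method: ortho C–H acetoxylation of a free phenol by a polarised mixed diacyl peroxide. The phenolic O–H hydrogen-bonds to the aroyl carbonyl of 10, and the phenol oxygen attacks the peroxide oxygen on the acetyl side, where the O–O antibonding orbital is larger and from which the better leaving group departs (3-chlorobenzoic acid pKa about 3.8, acetic acid 4.8). The resulting aryl peracetate 11 trades its weak O–O bond for a C–O bond in a [3,3]-sigmatropic shift to dienone 12, which tautomerises to 13. C4' is the only ortho carbon bearing hydrogen. The other ortho carbon, C2', is crowded by the side chain, and its doubly flanked methoxy group is twisted out of conjugation, so ipso attack is disfavoured. The cyclic delivery also avoids the para position. The acetyl lands by construction on the new O4' and leaves O3'–H free. The prenyl alkene and ring A offer no O–H to engage the reagent, and acyclic diacyl peroxides neither epoxidise alkenes nor oxidise anisoles at this temperature. Product 13 has both ortho positions filled and is deactivated, so oxidation stops there. The closest known reaction types are the ortho-benzoyloxylation of phenols with dibenzoyl peroxide and the [3,3] shift of N-aryl-O-acylhydroxylamines to ortho-acyloxyanilides. Selective acetoxy transfer from a mixed peroxide, and its use on a guaiacol-type phenol carrying an alkene, has not been shown.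

**Compound list**
1 | 3-hydroxy-2-methoxybenzaldehyde | COc1c(O)cccc1C=O | starting material
2 | diethyl (3,5-dimethoxybenzyl)phosphonate | CCOP(=O)(Cc1cc(OC)cc(OC)c1)OCC | starting material
3 | 3-[(E)-2-(3,5-dimethoxyphenyl)ethenyl]-2-methoxyphenol | COc1cc(/C=C/c2cccc(O)c2OC)cc(OC)c1 | intermediate
4 | 3-[2-(3,5-dimethoxyphenyl)ethyl]-2-methoxyphenol | COc1cc(CCc2cccc(O)c2OC)cc(OC)c1 | intermediate
5 | prenyl bromide (1-bromo-3-methylbut-2-ene) | CC(C)=CCBr | starting material
6 | lithium 3-[2-(4-lithio-3,5-dimethoxyphenyl)ethyl]-2-methoxyphenolate (dilithio species) | COc1cc(CCc2cccc(O[Li])c2OC)cc(OC)c1[Li] | intermediate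
7 | 3-{2-[3,5-dimethoxy-4-(3-methylbut-2-en-1-yl)phenyl]ethyl}-2-methoxyphenol | COc1cc(CCc2cccc(O)c2OC)cc(OC)c1CC=C(C)C | intermediate
8 | 3-chloroperoxybenzoic acid | OOC(=O)c1cccc(Cl)c1 | starting material
9 | acetic acid | CC(=O)O | starting material
10 | acetyl 3-chlorobenzoyl peroxide | CC(=O)OOC(=O)c1cccc(Cl)c1 | intermediate
11 | 3-{2-[3,5-dimethoxy-4-(3-methylbut-2-en-1-yl)phenyl]ethyl}-2-methoxyphenyl ethaneperoxoate (aryl peracetate) | COc1cc(CCc2cccc(OOC(C)=O)c2OC)cc(OC)c1CC=C(C)C | intermediate
12 | 6-acetoxy-3-{2-[3,5-dimethoxy-4-(3-methylbut-2-en-1-yl)phenyl]ethyl}-2-methoxycyclohexa-2,4-dien-1-one (racemic transient dienone) | COc1cc(CCC2=C(OC)C(=O)C(OC(C)=O)C=C2)cc(OC)c1CC=C(C)C | intermediate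
13 | 4-{2-[3,5-dimethoxy-4-(3-methylbut-2-en-1-yl)phenyl]ethyl}-2-hydroxy-3-methoxyphenyl acetate | COc1cc(CCc2ccc(OC(C)=O)c(O)c2OC)cc(OC)c1CC=C(C)C | target

**Step count**
- Total: 5 steps.
- Longest linear sequence: 4 steps (steps 1, 2, 3 and 5). Step 4 is a one-step reagent branch.

**Three steps most likely to fail**

**Step 5 (the proposed new acetoxylation).**
- Risks:
  - attack at the methoxy-bearing ortho carbon, giving an ortho-quinol acetate;
  - transfer of the 3-chlorobenzoyloxy group instead of the acetoxy group;
  - simple O-acetylation of the phenol, which releases peracid that epoxidises the prenyl group;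
  - radical-pair leakage with loss of CO2;
  - migration of the acetyl to O3' on work-up.
- Fallback (known chemistry), setting out from 7 and coming back at 13. Magnesium-mediated ortho-formylation (MgCl2, Et3N, paraformaldehyde, MeCN, reflux) can only strike the free ortho position. It gives 4-{2-[3,5-dimethoxy-4-(3-methylbut-2-en-1-yl)phenyl]ethyl}-2-hydroxy-3-methoxybenzaldehyde F1. Dakin oxidation (30% H2O2, NaOH, THF/H2O, 0 °C, under N2) leaves the isolated electron-rich alkene untouched. It gives 4-{2-[3,5-dimethoxy-4-(3-methylbut-2-en-1-yl)phenyl]ethyl}-3-methoxybenzene-1,2-diol F2. Monoacetylation with Ac2O (1.0 equiv) and pyridine in CH2Cl2 at −20 °C takes place at the less hindered 4'-OH, because the 3'-OH is flanked on both sides and hydrogen-bonded to the methoxy group. This gives 13.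

**Step 3 (metalation and prenylation of the unprotected phenol).**
- Risks: poor solubility of the dianion, incomplete or misdirected lithiation, and some O-prenylation.
- Fallback, setting out from 5 and 1 and coming back at 7. Here the prenyl group is installed before the two halves are joined. Purchased 3,5-dimethoxybenzyl alcohol (COc1cc(CO)cc(OC)c1) is treated with n-BuLi (2.2 equiv) in THF at 0 °C, then with CuBr·SMe2 and 5. This gives [3,5-dimethoxy-4-(3-methylbut-2-en-1-yl)phenyl]methanol F3. Direct phosphonylation of the benzylic alcohol (P(OEt)3, ZnI2, toluene, reflux) gives diethyl {[3,5-dimethoxy-4-(3-methylbut-2-en-1-yl)phenyl]methyl}phosphonate F4. Horner–Wadsworth–Emmons reaction with 1 (KOtBu, 2.3 equiv, DMF) gives 3-[(E)-2-[3,5-dimethoxy-4-(3-methylbut-2-en-1-yl)phenyl]ethenyl]-2-methoxyphenol F5. Diimide reduction (TsNHNH2, NaOAc, DME/H2O, reflux) reduces the disubstituted stilbene bond faster than the trisubstituted prenyl alkene and gives 7.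

**Step 1 (olefination of a free phenolic aldehyde).**
- Risks: low solubility of the potassium phenoxide, and a sluggish or incomplete reaction.
- Fallback, setting out from 1 and coming back at 4, so step 2 is bypassed. Purchased 3,5-dimethoxybenzyl chloride and Mg turnings in 2-MeTHF (slow addition) give 3,5-dimethoxybenzylmagnesium chloride F6. Adding 2.2 equiv of it to 1 at 0 °C gives racemic 3-[2-(3,5-dimethoxyphenyl)-1-hydroxyethyl]-2-methoxyphenol F7. Benzylic hydrogenolysis (H2, 10% Pd/C, EtOH, cat. HCl) removes the hydroxyl group and gives 4.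

**Further compounds**
F1 | step 5 | 4-{2-[3,5-dimethoxy-4-(3-methylbut-2-en-1-yl)phenyl]ethyl}-2-hydroxy-3-methoxybenzaldehyde | COc1cc(CCc2ccc(C=O)c(O)c2OC)cc(OC)c1CC=C(C)C
F2 | step 5 | 4-{2-[3,5-dimethoxy-4-(3-methylbut-2-en-1-yl)phenyl]ethyl}-3-methoxybenzene-1,2-diol | COc1cc(CCc2ccc(O)c(O)c2OC)cc(OC)c1CC=C(C)C
F3 | step 3 | [3,5-dimethoxy-4-(3-methylbut-2-en-1-yl)phenyl]methanol | COc1cc(CO)cc(OC)c1CC=C(C)C
F4 | step 3 | diethyl {[3,5-dimethoxy-4-(3-methylbut-2-en-1-yl)phenyl]methyl}phosphonate | CCOP(=O)(Cc1cc(OC)c(CC=C(C)C)c(OC)c1)OCC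
F5 | step 3 | 3-[(E)-2-[3,5-dimethoxy-4-(3-methylbut-2-en-1-yl)phenyl]ethenyl]-2-methoxyphenol | COc1cc(/C=C/c2cccc(O)c2OC)cc(OC)c1CC=C(C)C
F6 | step 1 | 3,5-dimethoxybenzylmagnesium chloride | COc1cc(C[Mg]Cl)cc(OC)c1
F7 | step 1 | 3-[2-(3,5-dimethoxyphenyl)-1-hydroxyethyl]-2-methoxyphenol (racemic) | COc1cc(CC(O)c2cccc(O)c2OC)cc(OC)c1
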